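Readings and results are calculated for an exercise; the scatter is artificial.

Ask which flask leads in the share of target. Here is what stands on the bench:

| flask | starting material | coupling partner | temperature | remark | time |
|---|---|---|---|---|---|
| green | 0.14 M | 0.050 M | −2 °C | run made earlier |  |
| blue | 0.22 M | 0.050 M | 47 °C | run made earlier |  |
| violet | 0.10 M | 0.10 M | −2 °C | run made earlier |  |
| larch | 0.10 M | 0.0500 M | 5 °C |  | 6.0 h |
| elm | 0.10 M | 0.0500 M | 35 °C |  | 6.0 h |
| alder | 0.10 M | 0.0500 M | 65 °C |  | 6.0 h |
| oak | 0.10 M | 0.0500 M | −25 °C |  | 6.0 h |

green run (percent of the starting material charged)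

| time / h | target / % | isomer of the product A / % |
|---|---|---|
| 0.250 | 0 | 0.3 |
| 0.500 | 0 | 0 |
| 0.833 | 0.4 | 0.1 |
| 1.33 | 0.4 | 0 |
| 2.00 | 0.5 | 0 |
| 4.00 | 0.4 | 0.5 |

blue run (percent of the starting material charged)

| time / min | target / % | isomer of the product A / % |
|---|---|---|
| 5.00 | 0.3 | 1.5 |
| 10.0 | 0 | 1.3 |
| 15.0 | 0 | 3.1 |
| 20.0 | 0 | 3.1 |
| 25.0 | 0.1 | 3.8 |
| 30.0 | 0 | 5.1 |

violet run (percent of the starting material charged)

| time / h | target / % | isomer of the product A / % |
|---|---|---|
| 0.250 | 0 | 0 |
| 0.500 | 0.2 | 0.2 |
| 1.00 | 0.8 | 0.9 |
| 2.00 | 0 | 0 |
| 4.00 | 1.1 | 1.9 |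

(each reading ± 0.5 percentage points)

- which flask leads in share of target in all that became target or isomer of the product A or isomer of the product B ("all alike" within 1.5 percentage points) (larch / elm / alder / oak / all alike)
- share of target in all that became target or isomer of the product A or isomer of the product B, larch
- share of target in all that became target or isomer of the product A or isomer of the product B, elm
- share of target in all that became target or isomer of the product A or isomer of the product B, alder
- share of target in all that became target or isomer of the product A or isomer of the product B, oak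



Don't reckon with the share. Reckon with the odds, a selectivity factor: target over the rest of the product. The share is then odds over one plus odds. Isomer of the product B was not read, so take target over isomer of the product A.

Start with a contradiction at −2 °C. The green run sums to 1.70% target against 0.900% isomer of the product A. The violet run sums to 2.10% against 3.00%. So violet, with twice the coupling partner and less starting material than green, seems to cut the odds from 1.89 to 0.700.

Now weigh the scatter. A green sum carries about 1.2 percentage points, more than the green gap of 0.8 points. A violet sum carries about 1.1 points, more than the violet gap of 0.9 points. So pool the two runs. The cold odds read 0.974.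

The blue run at 47 °C sums to 0.400% against 17.9%, so its odds of 0.0223 are lower than the cold odds. Blue also holds more starting material than green, so the two runs differ in more than temperature. My reckoning commits to this: oak, colder than the other flasks, leads, with a share I estimate above 49.3%.

The forecast goes further and prints numbers: 33% for larch, 7% for elm, 2% for alder and 72% for oak. Its words are “Oak, the coldest flask, should lead”.

The flasks give 30.4% for larch, 8.17% for elm, 12.3% for alder and 69.7% for oak, so oak leads.

    starting material ⇌ tight pair (K = 2.70 × 10⁻⁴, k = 0.350 /h, Ea = 92.0 kJ/mol, ΔH = −30.0 kJ/mol)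
    coupling partner + tight pair → target (k = 730 /M/h, Ea = 55.0 kJ/mol)
    target ⇌ isomer of the product B (K = 0.260, k = 0.0730 /h, Ea = 101 kJ/mol, ΔH = 12.0 kJ/mol)
    coupling partner + loose pair → isomer of the product A (k = 11000 /M/h, Ea = 37.0 kJ/mol)
    tight pair ⇌ loose pair (K = 3.40, k = 300 /h, Ea = 86.0 kJ/mol, ΔH = −46.0 kJ/mol)
    (constants at 35 °C)

Oak's odds at −25 °C are 2.30, higher than the cold odds of 0.974 read at −2 °C. Take the neighbouring flask, like oak but charged with 0.013 M of coupling partner. Try the odds in proportion to c(coupling partner). That gives 0.599, so a share of 37.5%. The neighbouring flask gives 38.7%.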